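How much product stands in the flask at 50 min, and which change adds most? Counting turnovers answers both: product made per free catalyst charged, with the curve drawn in that count.

| setting | epsilon | beta | flask |
|---|---|---|---|
| substrate | 2 M | 2 M | 2.0 M |
| solid reagent | 0.60 equiv | 1.2 equiv | 1.20 equiv |
| free catalyst | 1 mol% | 0.5 mol% | 1 mol% |
| remark | run made earlier | run made earlier |  |
| time |  |  | 50 min |

| run | time / min | product / % | substrate / % |
|---|---|---|---|
| epsilon | 5.00 | 1.2 | 98.5 |
| epsilon | 12.0 | 3.4 | 96.9 |
| epsilon | 25.0 | 7.5 | 93.0 |
| epsilon | 60.0 | 16.5 | 83.2 |
| beta | 8.00 | 0.1 | 99.4 |
| beta | 20.0 | 2.3 | 96.9 |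
| beta | 40.0 | 6.9 | 92.9 |
| beta | 60.0 | 10.6 | 89.6 |

(scatter of a reading: 0.5 percentage points)

- solid reagent is a solid; its amount is given per volume of the solution
- the analysis behind the earlier runs scatters by 0.5 percentage points, standard deviation
- at the start none of the solid reagent is in solution
- coupling partner is what solid reagent becomes in solution

1. the product standing at 50 min, as a percentage of the substrate charged
2. concentration of coupling partner in solution at 25 min, in percent of saturation
3. the change that raises the amount of product at 50 min, in percent of the substrate charged most ("none" if none brings more than 2 percentage points) (Thursday's / Tuesday's / Saturday's / none)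
4. amount of product at 50 min, in percent of the substrate charged, after Saturday's

- Thursday's: doubling the dissolution coefficient of the solid reagent, all else as stated
- Tuesday's: doubling the solubility of the solid reagent, all else as stated
- Saturday's: doubling the amount of free catalyst, all else as stated

The flask shares its substrate and solid reagent with the beta run and its free catalyst with the epsilon run, so neither run is the flask itself, and this reckoning carries the beta run over by the count, with the epsilon run held beside it. The beta run starts nearly flat, with 0.1% at 8.00 min, a reading inside the scatter of 0.5 percentage points. The slope of the beta run, in turnovers each minute, then rises and bends mildly, as far as the scatter lets it be read: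

20.0 min to 40.0 min: 0.460 min⁻¹

40.0 min to 60.0 min: 0.370 min⁻¹

Between those last readings, the beta run stands at 50 min at

N = 17.5

This is the turnover count (turnover number) at that time, product per free catalyst charged. The substrate charged in the flask offers 100 turnovers, so the curve should still be climbing.

The flask has twice the free catalyst of the beta run. If the count holds, this reckoning gives:

product = N × 1 mol% = 17.5%

Saturday's = 35.0%

The reckoning therefore picks Saturday's; solubility and dissolution were varied in no run. The figure is held as a high side, since the epsilon run, with the flask's free catalyst and less solid, counts 13.9.

The forecast says 16% (13.5% to 19%), lower than this reckoning. It puts coupling partner at 45% of saturation (20% to 75%) and Saturday's at 22% (17.5% to 29%). It names Tuesday's as best, differing from the reckoning: “The rate scales directly with solubility, so doubling it roughly doubles product.”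

The flask gives 15.9%, with coupling partner at 82.2% of saturation at 25 min. The best change is Saturday's, worth 13 points against 6.5 points for Tuesday's and 1.6 points for Thursday's, and it reaches 28.5%. At 12.6 min coupling partner is made 2.01 times as fast as it is used up. The count in the flask is 15.9 against the N of 17.5, and after Saturday's it is lower, 14.2, so doubling free catalyst multiplies the product by 1.79, and the reckoned 35.0% stands 6.5 points above the flask.

    coupling partner + free catalyst ⇌ catalyst intermediate A (K = 0.510 L mol⁻¹, k = 1.16 L mol⁻¹ s⁻¹)
    solid reagent ⇌ coupling partner, rate k2*(cs2 - [coupling partner]) while solid is left; crystals form when [coupling partner] > cs2 (solubility = 0.900 M, k = 0.00219 s⁻¹)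
    catalyst intermediate C → free catalyst + product (k = 0.548 s⁻¹)
    coupling partner → decomposed reagent (k = 2.54 × 10⁻⁴ s⁻¹)
    catalyst intermediate A ⇌ catalyst intermediate B (K = 0.319, k = 4.18 s⁻¹)
    substrate + catalyst intermediate B ⇌ catalyst intermediate C (K = 0.160 L mol⁻¹, k = 0.0748 L mol⁻¹ s⁻¹)

For the neighbour flask with 0.4 mol% of free catalyst, N gives 7.00%. That flask gives 6.81%, a count of 17.0.

The data were generated by integration for substances that don't exist.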